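**Plan**

- Retrosynthetic cuts, in order: the three methoxymethyl ethers; the C3–C4 bond of ring C; the O1–C2 ether bond; the C1'–C(=O) bond; last, the methyl–carbon and vinyl–carbon bonds of the quaternary carbon on C5', which leads back to the acetyl group of paeonol.
- Enabling feature: in ring B the quaternary carbon of the 2-methylbut-3-en-2-yl group sits on C5', ortho to the C4' hydroxyl. It is therefore the exocyclic carbon of an o-quinone methide whose oxygen is O4', and paeonol already carries acetyl, hydroxyl and methoxyl on C5', C4' and C2'.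
- Forward order: ring B is completed first (steps 1–4), and its C1' bromide is exchanged for a chloroacetyl group (step 5). The chloro ketone is then etherified with the ring A aldehyde made from 2,4,6-trihydroxybenzaldehyde (steps 6–7). Ring C is the only ring formed, last, by a crossed benzoin closure (step 8).
- Stereochemistry: the single stereocentre C3 (R) is created in step 8 under control of a chiral triazolium carbene, by attack on the Si face of the aryl ketone. C3 carries no hydrogen, so the final acetal cleavage cannot epimerise it.

Key step: step 3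

Assumption: the (5aR,10bS) antipode of the aminoindanol-derived triazolium salt is taken as the one that directs the cyclisation of step 8 to the Si face of the ketone; both antipodes are commercial, so if the sense proves opposite the mirror-image salt is used with no other change.

**Route**

Step 1
Reactants: 1 paeonol (1-(2-hydroxy-4-methoxyphenyl)ethan-1-one)
Product: 2 1-(5-bromo-2-hydroxy-4-methoxyphenyl)ethan-1-one
Conditions: NBS (1.05 equiv), MeCN, 0 → 25 °C
Reagents that add atoms: N-bromosuccinimide, O=C1CCC(=O)N1Br
Why: Electrophilic aromatic bromination should go to C5, which is para to the hydroxyl and ortho to the methoxyl, whereas C3 is flanked by two substituents and the acetyl group deactivates its own ortho and para carbons.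

Step 2
Reactants: 2 1-(5-bromo-2-hydroxy-4-methoxyphenyl)ethan-1-one
Product: 3 2-acetyl-4-bromo-5-methoxyphenyl tert-butyl carbonate
Conditions: Boc2O, DMAP (cat.), iPr2NEt, CH2Cl2, 0 → 25 °C
Reagents that add atoms: di-tert-butyl dicarbonate, CC(C)(C)OC(=O)OC(=O)OC(C)(C)C
Why: DMAP-catalysed O-acylation of the hydrogen-bonded phenol should give the aryl tert-butyl carbonate, the usual trigger group for anionic o-quinone methide generation.

Step 3
Reactants: 3 2-acetyl-4-bromo-5-methoxyphenyl tert-butyl carbonate; 4 methylmagnesium bromide; 5 vinylmagnesium bromide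
Product: 9 4-bromo-5-methoxy-2-(2-methylbut-3-en-2-yl)phenol, via tertiary magnesium alkoxide 6 (not isolated), via Boc-transferred magnesium phenoxide 7 (not isolated), via dimethyl o-quinone methide 8 (not isolated)
Conditions: MeMgBr (1.05 equiv), Et2O, −78 °C; then CH2=CHMgBr (3 equiv, THF), −78 → 0 °C; aq NH4Cl
Reagents that add atoms: methylmagnesium bromide 4, C[Mg]Br; vinylmagnesium bromide 5, C=C[Mg]Br
Why: MeMgBr adds to the acetyl carbonyl of 3 to give alkoxide 6, whose oxygen takes the tert-butoxycarbonyl group from the neighbouring phenol oxygen through a six-membered transition state (7); the magnesium phenoxide then expels tert-butyl carbonate, which falls apart to CO2 and tert-butoxide, and the o-quinone methide 8 with two methyl groups on its exocyclic carbon is attacked at that carbon by vinylmagnesium bromide in a 1,4-addition that restores the aromatic ring and completes the quaternary carbon. The closest known reaction type is the low-temperature anionic generation of o-quinone methides from O-Boc salicylaldehydes and O-Boc o-hydroxyaryl ketones, followed by 1,4-addition of a second organomagnesium reagent (three-component synthesis of ortho-alkylated phenols). No ring is closed and no stereocentre is formed, because the new quaternary carbon carries two identical methyl groups. Three selectivities are needed: addition to the ketone before the carbonate (the ketone is the more electrophilic carbonyl at −78 °C and is chelated to magnesium together with the carbonate oxygen); 1,4-addition faster than the 1,5-hydrogen shift or deprotonation that would give the isopropenylphenol (8 forms only on warming, when a threefold excess of the vinyl reagent is already present and magnesium is bound to the quinone methide oxygen); and an untouched aryl bromide (methyl and vinyl Grignard reagents do not undergo bromine–magnesium exchange below 0 °C). The methoxyl para to the benzylic carbon eases the ionisation to 8, and the regiochemistry is fixed by paeonol, whose acetyl group already stands on C5' next to the C4' oxygen.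

Step 4
Reactants: 9 4-bromo-5-methoxy-2-(2-methylbut-3-en-2-yl)phenol
Product: 10 1-bromo-2-methoxy-4-(methoxymethoxy)-5-(2-methylbut-3-en-2-yl)benzene
Conditions: MOMCl, iPr2NEt, CH2Cl2, 0 → 40 °C
Reagents that add atoms: chloromethyl methyl ether, COCCl
Why: O-Alkylation of the phenol with the highly reactive chloromethyl ether (Williamson-type acetal formation) should proceed even next to the tertiary alkyl group, and the methoxymethyl group tolerates organolithium, carbonate and carbene conditions and is later removed without hydrogenation, which the vinyl group would not survive.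

Step 5
Reactants: 10 1-bromo-2-methoxy-4-(methoxymethoxy)-5-(2-methylbut-3-en-2-yl)benzene; 11 2-chloro-N-methoxy-N-methylacetamide
Product: 14 2-chloro-1-[2-methoxy-4-(methoxymethoxy)-5-(2-methylbut-3-en-2-yl)phenyl]ethan-1-one, via aryllithium 12 (not isolated), via lithium hemiaminal alkoxide 13 (not isolated)
Conditions: n-BuLi (1.05 equiv), THF, −78 °C; then ClCH2C(O)N(OMe)Me, −78 → −20 °C; aq NH4Cl
Reagents that add atoms: 2-chloro-N-methoxy-N-methylacetamide 11, CON(C)C(=O)CCl
Why: Bromine–lithium exchange is much faster at −78 °C than ortho-lithiation next to the ether groups, and the aryllithium acylates the N-methoxy-N-methylamide through the stable lithium chelate 13, which releases the α-chloro ketone only on work-up (Weinreb ketone synthesis), so a second addition is avoided.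

Step 6
Reactants: 15 2,4,6-trihydroxybenzaldehyde
Product: 16 2-hydroxy-4,6-bis(methoxymethoxy)benzaldehyde
Conditions: MOMCl (2.2 equiv), iPr2NEt, CH2Cl2, 0 → 25 °C
Reagents that add atoms: chloromethyl methyl ether, COCCl
Why: Selective acetal protection should stop at the bis-ether, because after the 4-hydroxyl and one ortho hydroxyl have reacted the last hydroxyl is held in a hydrogen bond to the aldehyde and is the least nucleophilic.

Step 7
Reactants: 14 2-chloro-1-[2-methoxy-4-(methoxymethoxy)-5-(2-methylbut-3-en-2-yl)phenyl]ethan-1-one; 16 2-hydroxy-4,6-bis(methoxymethoxy)benzaldehyde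
Product: 17 2-{2-[2-methoxy-4-(methoxymethoxy)-5-(2-methylbut-3-en-2-yl)phenyl]-2-oxoethoxy}-4,6-bis(methoxymethoxy)benzaldehyde
Conditions: K2CO3, DMF, 25 °C
Reagents that add atoms: none
Why: Williamson ether synthesis, in which the phenoxide displaces chloride from the carbonyl-activated CH2Cl group; the mild carbonate base at room temperature should keep the product from condensing to an aroylbenzofuran (Rap–Stoermer reaction), the more so as the aldehyde is electron-rich.

Step 8
Reactants: 17 2-{2-[2-methoxy-4-(methoxymethoxy)-5-(2-methylbut-3-en-2-yl)phenyl]-2-oxoethoxy}-4,6-bis(methoxymethoxy)benzaldehyde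
Product: 18 (3R)-3-hydroxy-3-[2-methoxy-4-(methoxymethoxy)-5-(2-methylbut-3-en-2-yl)phenyl]-5,7-bis(methoxymethoxy)-2,3-dihydro-4H-chromen-4-one
Conditions: (5aR,10bS)-2-(pentafluorophenyl)-5a,10b-dihydro-4H,6H-indeno[2,1-b][1,2,4]triazolo[4,3-d][1,4]oxazin-2-ium tetrafluoroborate (10 mol%), Et3N (10 mol%), toluene, 25 °C
Reagents that add atoms: none
Why: Carbene-catalysed enantioselective intramolecular crossed benzoin reaction, precedented for 2-(2-aryl-2-oxoethoxy)benzaldehydes: the carbene turns the aldehyde carbon into a catalyst-bound acyl anion equivalent that attacks the tethered ketone in a 6-exo-trig closure to form C3–C4, and the aminoindanol framework blocks one face so that the bond forms on the Si face of the aryl ketone and C3 becomes R.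

Step 9
Reactants: 18 (3R)-3-hydroxy-3-[2-methoxy-4-(methoxymethoxy)-5-(2-methylbut-3-en-2-yl)phenyl]-5,7-bis(methoxymethoxy)-2,3-dihydro-4H-chromen-4-one
Product: 19 (3R)-3,5,7-trihydroxy-3-[4-hydroxy-2-methoxy-5-(2-methylbut-3-en-2-yl)phenyl]-2,3-dihydro-4H-chromen-4-one
Conditions: HCl (2 M) in MeOH–THF, 25 → 40 °C
Reagents that add atoms: none
Why: Acid-catalysed transacetalisation with methanol removes the three methoxymethyl groups as dimethoxymethane, while the aryl methyl ether, the tertiary α-ketol (no α-hydrogen, ionisation disfavoured by the adjacent carbonyl) and the vinyl group on a quaternary carbon should not react with dilute acid at this temperature, so C3 stays R.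

**Compound list**

1 | paeonol, 1-(2-hydroxy-4-methoxyphenyl)ethan-1-one | CC(=O)c1ccc(OC)cc1O | starting material
2 | 1-(5-bromo-2-hydroxy-4-methoxyphenyl)ethan-1-one | CC(=O)c1cc(Br)c(OC)cc1O | intermediate
3 | 2-acetyl-4-bromo-5-methoxyphenyl tert-butyl carbonate | CC(=O)c1cc(Br)c(OC)cc1OC(=O)OC(C)(C)C | intermediate
4 | methylmagnesium bromide | C[Mg]Br | starting material
5 | vinylmagnesium bromide | C=C[Mg]Br | starting material
6 | bromomagnesium 2-[5-bromo-2-(tert-butoxycarbonyloxy)-4-methoxyphenyl]propan-2-olate (formed in the flask) | CC(C)(O[Mg]Br)c1cc(Br)c(OC)cc1OC(=O)OC(C)(C)C | intermediate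
7 | bromomagnesium 4-bromo-2-[2-(tert-butoxycarbonyloxy)propan-2-yl]-5-methoxyphenolate (formed in the flask) | CC(C)(OC(=O)OC(C)(C)C)c1cc(Br)c(OC)cc1O[Mg]Br | intermediate
8 | 4-bromo-3-methoxy-6-(propan-2-ylidene)cyclohexa-2,4-dien-1-one (formed in the flask) | CC(C)=C1C=C(Br)C(OC)=CC1=O | intermediate
9 | 4-bromo-5-methoxy-2-(2-methylbut-3-en-2-yl)phenol | C=CC(C)(C)c1cc(Br)c(OC)cc1O | intermediate
10 | 1-bromo-2-methoxy-4-(methoxymethoxy)-5-(2-methylbut-3-en-2-yl)benzene | C=CC(C)(C)c1cc(Br)c(OC)cc1OCOC | intermediate
11 | 2-chloro-N-methoxy-N-methylacetamide | CON(C)C(=O)CCl | starting material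
12 | [2-methoxy-4-(methoxymethoxy)-5-(2-methylbut-3-en-2-yl)phenyl]lithium (formed in the flask) | C=CC(C)(C)c1cc([Li])c(OC)cc1OCOC | intermediate
13 | lithium 2-chloro-1-[methoxy(methyl)amino]-1-[2-methoxy-4-(methoxymethoxy)-5-(2-methylbut-3-en-2-yl)phenyl]ethan-1-olate (formed in the flask, racemic) | C=CC(C)(C)c1cc(C(O[Li])(CCl)N(C)OC)c(OC)cc1OCOC | intermediate
14 | 2-chloro-1-[2-methoxy-4-(methoxymethoxy)-5-(2-methylbut-3-en-2-yl)phenyl]ethan-1-one | C=CC(C)(C)c1cc(C(=O)CCl)c(OC)cc1OCOC | intermediate
15 | 2,4,6-trihydroxybenzaldehyde | O=Cc1c(O)cc(O)cc1O | starting material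
16 | 2-hydroxy-4,6-bis(methoxymethoxy)benzaldehyde | O=Cc1c(O)cc(OCOC)cc1OCOC | intermediate
17 | 2-{2-[2-methoxy-4-(methoxymethoxy)-5-(2-methylbut-3-en-2-yl)phenyl]-2-oxoethoxy}-4,6-bis(methoxymethoxy)benzaldehyde | C=CC(C)(C)c1cc(C(=O)COc2cc(OCOC)cc(OCOC)c2C=O)c(OC)cc1OCOC | intermediate
18 | (3R)-3-hydroxy-3-[2-methoxy-4-(methoxymethoxy)-5-(2-methylbut-3-en-2-yl)phenyl]-5,7-bis(methoxymethoxy)-2,3-dihydro-4H-chromen-4-one | C=CC(C)(C)c1cc([C@@]2(O)COc3cc(OCOC)cc(OCOC)c3C2=O)c(OC)cc1OCOC | intermediate
19 | (3R)-3,5,7-trihydroxy-3-[4-hydroxy-2-methoxy-5-(2-methylbut-3-en-2-yl)phenyl]-2,3-dihydro-4H-chromen-4-one | C=CC(C)(C)c1cc([C@@]2(O)COc3cc(O)cc(O)c3C2=O)c(OC)cc1O | target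

**Step count and risks**

Total steps: 9. Longest linear sequence: 8 (steps 1–5 and 7–9); step 6 is a one-step side branch to the ring A aldehyde.

Steps most likely to fail:

1. Step 3. The quinone methide 8 may lose a proton from one of its methyl groups (1,5-hydrogen shift or deprotonation by the Grignard reagent) faster than the vinyl reagent adds to its fully substituted carbon, or the hindered tertiary alkoxide may fail to take over the carbonate group. The fallback builds the quaternary carbon by enolate methylation and the vinyl group by Wittig methylenation; it sets out from 2 and comes back at 10. Compound 2 is protected with MOMCl and iPr2NEt in CH2Cl2 as 1-[5-bromo-4-methoxy-2-(methoxymethoxy)phenyl]ethan-1-one F1. Wittig reaction with the ylide from (methoxymethyl)triphenylphosphonium chloride and KN(SiMe3)2 in THF should give the enol ether 1-bromo-2-methoxy-4-(methoxymethoxy)-5-(1-methoxyprop-1-en-2-yl)benzene F2 as an E/Z mixture. Brief hydrolysis with 1 M HCl in THF at 0 °C, under which the enol ether reacts far faster than the aryl acetal, should give racemic 2-[5-bromo-4-methoxy-2-(methoxymethoxy)phenyl]propanal F3. Methylation of its enolate with KOtBu and MeI in THF should give 2-[5-bromo-4-methoxy-2-(methoxymethoxy)phenyl]-2-methylpropanal F4, and methylenation with the ylide from methyltriphenylphosphonium bromide and KOtBu gives 10.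

2. Step 8. The bulky chiral carbene may add only slowly to an aldehyde flanked by two ortho oxygen substituents, the electron-rich ortho-substituted ketone may be attacked with poor facial discrimination, or base-induced aldol condensation to the aroylbenzofuran may compete. The fallback gives up catalyst control in favour of resolution; it sets out from 17 and comes back at 18. Cyclisation of 17 with the small achiral carbene from 3-benzyl-5-(2-hydroxyethyl)-4-methylthiazolium chloride and Et3N in THF should give racemic 3-hydroxy-3-[2-methoxy-4-(methoxymethoxy)-5-(2-methylbut-3-en-2-yl)phenyl]-5,7-bis(methoxymethoxy)-2,3-dihydro-4H-chromen-4-one F5. Its enantiomers are then separated by preparative chromatography on an amylose tris(3,5-dimethylphenylcarbamate) stationary phase, and the (3R) enantiomer is 18.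

3. Step 5. The aryllithium may act as a base towards the acidic CH2Cl protons of amide 11, or be protonated or butylated before acylation, so that debrominated arene is returned. The fallback introduces the two-carbon ketone unit by cross-coupling; it sets out from 10 and comes back at 17. Stille coupling of 10 with tributyl(1-ethoxyvinyl)stannane (Pd(PPh3)4, toluene, 100 °C) should give 1-(1-ethoxyethenyl)-2-methoxy-4-(methoxymethoxy)-5-(2-methylbut-3-en-2-yl)benzene F6. NBS in THF–water at 0 °C should brominate the electron-rich enol ether much faster than the vinyl group on the quaternary carbon and give 2-bromo-1-[2-methoxy-4-(methoxymethoxy)-5-(2-methylbut-3-en-2-yl)phenyl]ethan-1-one F7, which alkylates 16 (K2CO3, DMF, 25 °C) to give 17.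

**Further compounds**

F1 | step 3 | 1-[5-bromo-4-methoxy-2-(methoxymethoxy)phenyl]ethan-1-one | CC(=O)c1cc(Br)c(OC)cc1OCOC
F2 | step 3 | 1-bromo-2-methoxy-4-(methoxymethoxy)-5-(1-methoxyprop-1-en-2-yl)benzene | COC=C(C)c1cc(Br)c(OC)cc1OCOC
F3 | step 3 | 2-[5-bromo-4-methoxy-2-(methoxymethoxy)phenyl]propanal | CC(C=O)c1cc(Br)c(OC)cc1OCOC
F4 | step 3 | 2-[5-bromo-4-methoxy-2-(methoxymethoxy)phenyl]-2-methylpropanal | CC(C)(C=O)c1cc(Br)c(OC)cc1OCOC
F5 | step 8 | racemic 3-hydroxy-3-[2-methoxy-4-(methoxymethoxy)-5-(2-methylbut-3-en-2-yl)phenyl]-5,7-bis(methoxymethoxy)-2,3-dihydro-4H-chromen-4-one | C=CC(C)(C)c1cc(C2(O)COc3cc(OCOC)cc(OCOC)c3C2=O)c(OC)cc1OCOC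
F6 | step 5 | 1-(1-ethoxyethenyl)-2-methoxy-4-(methoxymethoxy)-5-(2-methylbut-3-en-2-yl)benzene | C=CC(C)(C)c1cc(C(=C)OCC)c(OC)cc1OCOC
F7 | step 5 | 2-bromo-1-[2-methoxy-4-(methoxymethoxy)-5-(2-methylbut-3-en-2-yl)phenyl]ethan-1-one | C=CC(C)(C)c1cc(C(=O)CBr)c(OC)cc1OCOC
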